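The C1–C4′ tether and ring B are joined by one temporary bond. In the cis-fused decalin, the acyl carbon C4′ on C4 and ring carbon C7 both lie on the β face of ring B, so a C4′–C7 bond turns ring B into a bicyclo[2.2.2]octene. That cage is made in one intramolecular [4+2] cycloaddition of a ring B 1-silyloxy-1,3-diene (C7=C6–C5=C4a) with a tethered (E)-nitroalkene (C4=C4′): C4–C4a closes ring A, C4′–C7 closes the bridge, and C4, C4a and C7 follow from a preset C8a. The precursor is a 5-acyl-3-methyl-1-silyloxycyclohexa-1,3-diene whose C8a side chain (C1 ketone, silylated C2 carbinol, C3 sec-butyl) ends in the nitroalkene. Fluoride-triggered retro-Henry cleavage later reopens C4′–C7.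

Key step: step 10

Remarks on the chemistry:
- Locants are those of the target decalin: C1 ring ketone, C2 carbinol, C3 sec-butyl carbon, C4 quaternary carbon with acyl carbon C4′, C4a/C8a ring fusion, C5 methyl carbon, C7 diol carbon; α is the face of H4a and H8a.
- Compounds 2–6 are racemic at C8a. Step 6 therefore delivers 11 as a pair of C8a epimers, and step 7 converts this pair into the single epimer 12. After step 7, C8a meets base only once, briefly and cold (step 9), before it is locked in the cage.
- Assumption: the two C8a epimers of 11 can be separated on silica or by preparative HPLC.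
- The sense of induction in step 6 is assigned by analogy with enolsilane additions to pyruvate esters catalysed by the same copper complex; should it prove opposite, the (R,R) ligand is used.
- C4′ of 15–17 is drawn as the epimer expected from suprafacial addition of the E alkene; this centre is erased in step 12.

Step 1
Reactants: 1 3-methoxy-5-methylbenzoic acid
Product: 3 (±)-3-methyl-5-oxocyclohex-3-ene-1-carboxylic acid, via dihydrobenzoic acid 2 (not isolated)
Conditions: Li, NH3(l), THF, tBuOH, −78 °C; NH4Cl; then 2 M HCl, THF, rt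
Reagents that add atoms: water, O
Why: Birch reduction of the benzoate places the two new sp3 carbons ipso and para to the carboxylate (C8a and C6), and mild acid hydrolysis of the methyl enol ether followed by migration of the C4a=C5 alkene into conjugation with the new C7 ketone should give the β-methyl enone, with C8a still racemic.

Step 2
Reactants: 3 (±)-3-methyl-5-oxocyclohex-3-ene-1-carboxylic acid
Product: 5 (±)-5-(2-ethoxyprop-2-enoyl)-3-methylcyclohex-2-en-1-one, via acid chloride 4 (not isolated)
Conditions: (COCl)2, DMF (cat.), CH2Cl2, 0 °C → rt; concentrate; tributyl(1-ethoxyvinyl)stannane, PdCl2(PPh3)2 (cat.), toluene, 80 °C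
Reagents that add atoms: tributyl(1-ethoxyvinyl)stannane, CCCC[Sn](CCCC)(CCCC)C(=C)OCC; oxalyl chloride, O=C(Cl)C(=O)Cl (chlorine of 4 only)
Why: Acid chloride formation and an acyl Stille coupling attach a masked acetyl group (C2 and its methyl) to C1 under neutral conditions that leave the enone untouched.

Step 3
Reactants: 5 (±)-5-(2-ethoxyprop-2-enoyl)-3-methylcyclohex-2-en-1-one
Product: 6 (±)-1-(3-methyl-5-oxocyclohex-3-en-1-yl)propane-1,2-dione
Conditions: 1 M HCl, THF, 0 °C → rt
Reagents that add atoms: water, O
Why: Acid hydrolysis of the α-keto enol ether unmasks the C2 ketone and gives the vicinal diketone.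

Step 4
Reactants: 7 (R)-2-methylbutanoic acid
Product: 8 (R)-2-methylbutan-1-ol
Conditions: LiAlH4, Et2O, 0 °C → rt; aqueous work-up
Reagents that add atoms: none
Why: Hydride reduction of the acid to the primary alcohol does not touch the α stereocentre, which becomes the sec-butyl centre of the target.

Step 5
Reactants: 8 (R)-2-methylbutan-1-ol
Product: 10 trimethyl[(4R)-2,4-dimethylhex-2-en-1-yl]silane (E/Z mixture), via (R)-2-methylbutanal 9 (not isolated)
Conditions: TEMPO (cat.), PhI(OAc)2, CH2Cl2, rt; NaHCO3 wash, dry; solution of 9 added to Ph3P=C(CH3)CH2SiMe3 [from EtPPh3Br, nBuLi, ICH2SiMe3, then nBuLi, THF], −78 °C → rt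
Reagents that add atoms: ethyltriphenylphosphonium bromide, CC[P+](c1ccccc1)(c1ccccc1)c1ccccc1.[Br-]; (iodomethyl)trimethylsilane, C[Si](C)(C)CI
Why: Oxoammonium oxidation gives the aldehyde without α-epimerisation, and a Wittig reaction with the β-silyl ylide (Seyferth–Fleming allylsilane synthesis) converts it directly into the allylsilane, whose alkene geometry is not controlled because step 6 is expected to be stereoconvergent.

Step 6
Reactants: 6 (±)-1-(3-methyl-5-oxocyclohex-3-en-1-yl)propane-1,2-dione; 10 trimethyl[(4R)-2,4-dimethylhex-2-en-1-yl]silane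
Product: 11 (2S,3R)-3-[(2R)-butan-2-yl]-2,4-dimethyl-1-[(1RS)-3-methyl-5-oxocyclohex-3-en-1-yl]-2-(trimethylsilyloxy)pent-4-en-1-one (pair of C8a epimers)
Conditions: [Cu((S,S)-tBu-box)](SbF6)2 (10 mol%; tBu-box = 2,2'-(propane-2,2-diyl)bis[(4S)-4-tert-butyl-4,5-dihydrooxazole]), CH2Cl2, −78 → −20 °C
Reagents that add atoms: none
Why: Hosomi–Sakurai (SE2′) allylation of the methyl ketone of the copper-chelated vicinal diketone, in which the bis(oxazoline) ligand shields one face of the chelate so that C2 should form as S, the open antiperiplanar transition state should give the needed 2,3-relationship (C3 R) from either alkene geometry as in enolsilane additions with this catalyst, the alkoxide is silylated by the departing Me3Si group, and, because the catalyst reads only the chelate while C8a of 6 is racemic, 11 is expected as a near-equal pair of C8a epimers.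

Step 7
Reactants: 11 (2S,3R)-3-[(2R)-butan-2-yl]-2,4-dimethyl-1-[(1RS)-3-methyl-5-oxocyclohex-3-en-1-yl]-2-(trimethylsilyloxy)pent-4-en-1-one (pair of C8a epimers)
Product: 12 (2S,3R)-3-[(2R)-butan-2-yl]-2,4-dimethyl-1-[(1R)-3-methyl-5-oxocyclohex-3-en-1-yl]-2-(trimethylsilyloxy)pent-4-en-1-one
Conditions: chromatography on SiO2 (or preparative HPLC); the (1S) fraction: DBU (0.2 equiv), toluene, 60 °C, then chromatography again (repeated)
Reagents that add atoms: none
Why: Base-mediated epimerisation by enolisation and reprotonation: C8a carries the only α-hydrogen of the C1 ketone, so the amidine base should return the unwanted (1S) epimer to a near-equal mixture that is separated again, each cycle channelling more material into 12, while C2 (quaternary), C3 (not α to a carbonyl), the silyl ether and the conjugated enone are left as they are.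

Step 8
Reactants: 12 (2S,3R)-3-[(2R)-butan-2-yl]-2,4-dimethyl-1-[(1R)-3-methyl-5-oxocyclohex-3-en-1-yl]-2-(trimethylsilyloxy)pent-4-en-1-one
Product: 13 (2S,3R,4E)-3-[(2R)-butan-2-yl]-2,4-dimethyl-1-[(1R)-3-methyl-5-oxocyclohex-3-en-1-yl]-5-nitro-2-(trimethylsilyloxy)pent-4-en-1-one
Conditions: AgNO2, TEMPO, 4 Å MS, 1,2-dichloroethane, 70 °C
Reagents that add atoms: silver nitrite, [Ag+].[O-]N=O
Why: Radical nitration in which NO2 adds to the terminal carbon of the 1,1-disubstituted alkene, TEMPO intercepts the tertiary radical, and loss of TEMPO–H toward the acidified CH2NO2 group should give the conjugated nitroalkene with the nitro group trans to the larger C3 substituent (E), the electron-poor enone staying untouched.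

Step 9
Reactants: 13 (2S,3R,4E)-3-[(2R)-butan-2-yl]-2,4-dimethyl-1-[(1R)-3-methyl-5-oxocyclohex-3-en-1-yl]-5-nitro-2-(trimethylsilyloxy)pent-4-en-1-one
Product: 14 (2S,3R,4E)-3-[(2R)-butan-2-yl]-1-[(1S)-5-(tert-butyldimethylsilyloxy)-3-methylcyclohexa-2,4-dien-1-yl]-2,4-dimethyl-5-nitro-2-(trimethylsilyloxy)pent-4-en-1-one
Conditions: TBSOTf, Et3N, CH2Cl2, −78 → −40 °C
Reagents that add atoms: tert-butyldimethylsilyl trifluoromethanesulfonate, CC(C)(C)[Si](C)(C)OS(=O)(=O)C(F)(F)F
Why: Soft enolisation (silyl triflate and amine) of the β-methyl enone is reversible through the ammonium triflate and should settle on the through-conjugated 1-silyloxy-1,3-diene formed by loss of the γ-proton at C4a, while low temperature and short contact spare the nitroalkene and the hindered C1 ketone with its C8a centre (the descriptor at that carbon changes from R to S only because the ring priorities change).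

Step 10
Reactants: 14 (2S,3R,4E)-3-[(2R)-butan-2-yl]-1-[(1S)-5-(tert-butyldimethylsilyloxy)-3-methylcyclohexa-2,4-dien-1-yl]-2,4-dimethyl-5-nitro-2-(trimethylsilyloxy)pent-4-en-1-one
Product: 15 tricyclic nitro adduct (ring A fused to a bicyclo[2.2.2]oct-5-ene; C7 bridgehead OTBS; C5=C6; C4′ nitro; C2 OTMS; C1 ketone)
Conditions: toluene (0.01 M), BHT (cat.), 110 °C, sealed tube, base-washed glass
Reagents that add atoms: none
Why: Proposed new method: a thermal, normal-demand intramolecular Diels–Alder reaction in which the silyloxydiene C7=C6–C5=C4a adds suprafacially to the nitroalkene, the nucleophilic terminus C4a bonding to the electrophilic β-carbon C4 and the silyloxy-bearing C7 to the nitro-bearing C4′ (concerted but asynchronous; a stepwise Mukaiyama–Michael addition followed by C-alkylation of the nitronate would give the same adduct, and a cyclic nitronate from O-attack should rearrange on heating). The closest known reactions are intramolecular Diels–Alder reactions of 5-tethered 1-silyloxycyclohexa-1,3-dienes and Diels–Alder reactions of oxygenated dienes with nitroalkenes; a β,β-disubstituted nitroalkene that builds a quaternary carbon in this role has no close precedent. Ring A closes as a six-membered ring across C4–C4a through the three-atom tether C1–C2–C3 anchored at C8a, and the C4′–C7 bond closes the two-carbon bridge of the bicyclo[2.2.2]octene. Because the tether starts at the sp3 carbon C8a, the dienophile can reach only the diene face syn to C1, so the preset C8a dictates C4a and C7; the tether must lie over the C8–C8a bridge, which places the C4 methyl endo and fixes C4, and the E geometry puts the nitro group endo at C4′. The regiochemistry needed is both the electronically favoured one and the only one the tether allows, carbon rather than oxygen closure is favoured by the absence of a Lewis acid, and the neutral, base-free medium keeps C8a, C3 and the nitroalkene from isomerising.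

Step 11
Reactants: 15 tricyclic nitro adduct
Product: 16 dihydro adduct (C5 methyl on the side of the C4–C4′ bridge; C6 now CH2)
Conditions: H2 (1–4 atm), 10% Pd/C, EtOAc, rt
Reagents that add atoms: none
Why: Heterogeneous hydrogenation should add H2 to the strained bicyclooctene alkene from the face of the C8–C8a bridge, because the endo C4 methyl and the nitro group cover the other face, which sets C5 with its methyl β in the later decalin, while the hindered secondary nitro group and the silyl ethers should survive in a neutral aprotic solvent.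

Step 12
Reactants: 16 dihydro adduct
Product: 18 cis-decalin-1,7-dione (2α-OH; 2β-Me; 3β-[(R)-sec-butyl]; 4α-Me; 4β-CH2NO2; 5β-Me; H4a and H8a α), via cage nitro diol 17 (not isolated)
Conditions: TBAF, THF, 0 °C → rt; NH4Cl (aq)
Reagents that add atoms: none
Why: Fluoride removes both silyl groups, and the bridgehead β-nitro alkoxide fragments by retro-Henry (retro-nitroaldol) cleavage of C4′–C7, driven by strain release and formation of the C7 ketone, to leave a nitromethyl group on C4 after protonation of the nitronate.

Step 13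
Reactants: 18 cis-decalin-1,7-dione with 4β-CH2NO2
Product: 20 4β-(4,5-dihydroisoxazol-3-yl) decalin-1,7-dione, via nitrile oxide 19 (not isolated)
Conditions: PhNCO, Et3N (cat.), ethylene (5 bar), toluene, 40 °C
Reagents that add atoms: ethylene, C=C
Why: Mukaiyama dehydration of the primary nitro group gives a hindered, slowly dimerising nitrile oxide that undergoes 1,3-dipolar cycloaddition with ethylene to a 2-isoxazoline, a masked β-hydroxy ketone that carries the two missing carbons; the hindered tertiary C2 alcohol should not be carbamoylated.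

Step 14
Reactants: 20 4β-(4,5-dihydroisoxazol-3-yl) decalin-1,7-dione
Product: 21 7-methylidene decalin-1-one
Conditions: Ph3PCH3Br, KOtBu (3 equiv each), THF, 0 °C → rt
Reagents that add atoms: methyltriphenylphosphonium bromide, C[P+](c1ccccc1)(c1ccccc1)c1ccccc1.[Br-]
Why: Wittig methylenation should be selective for the unhindered C7 cyclohexanone, since the C1 ketone is flanked by the ring fusion and by the C2 alkoxide formed in situ, which also disfavours enolisation toward C8a.

Step 15
Reactants: 21 7-methylidene decalin-1-one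
Product: 22 7α-hydroxy-7β-(hydroxymethyl) decalin-1-one
Conditions: OsO4 (5 mol%), NMO, acetone/H2O, rt
Reagents that add atoms: N-methylmorpholine N-oxide, C[N+]1([O-])CCOCC1; water, O
Why: Upjohn dihydroxylation in which OsO4 should add to the exocyclic alkene from the α face, because the β face of C7 is covered by the β substituents of the cis-fused core (the C4 heterocycle and the C5 methyl), so the tertiary OH ends up α and the CH2OH β.

Step 16
Reactants: 22 7α-hydroxy-7β-(hydroxymethyl) decalin-1-one
Product: 24 (2S,3R,4R,4aR,5R,7R,8aS)-3-[(2R)-butan-2-yl]-2,7-dihydroxy-7-(hydroxymethyl)-4-(3-hydroxypropanoyl)-2,4,5-trimethyloctahydronaphthalen-1(2H)-one, via β-hydroxy imine 23 (not isolated)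
Conditions: H2 (1 atm), Raney Ni, B(OH)3, MeOH/H2O (5:1), rt
Reagents that add atoms: water, O
Why: Hydrogenolysis of the isoxazoline N–O bond over Raney Ni and hydrolysis of the resulting β-hydroxy imine in the boric acid buffer release the 3-hydroxypropanoyl ketone without retro-aldol loss, the hindered C1 ketone being left alone.

Compound list
1 | 3-methoxy-5-methylbenzoic acid | COc1cc(C)cc(C(=O)O)c1 | starting material
2 | (±)-3-methoxy-5-methylcyclohexa-2,5-diene-1-carboxylic acid | COC1=CC(C(=O)O)C=C(C)C1 | intermediate
3 | (±)-3-methyl-5-oxocyclohex-3-ene-1-carboxylic acid | CC1=CC(=O)CC(C(=O)O)C1 | intermediate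
4 | (±)-3-methyl-5-oxocyclohex-3-ene-1-carbonyl chloride | CC1=CC(=O)CC(C(=O)Cl)C1 | intermediate
5 | (±)-5-(2-ethoxyprop-2-enoyl)-3-methylcyclohex-2-en-1-one | CCOC(=C)C(=O)C1CC(C)=CC(=O)C1 | intermediate
6 | (±)-1-(3-methyl-5-oxocyclohex-3-en-1-yl)propane-1,2-dione | CC(=O)C(=O)C1CC(C)=CC(=O)C1 | intermediate
7 | (R)-2-methylbutanoic acid | CC[C@@H](C)C(=O)O | starting material
8 | (R)-2-methylbutan-1-ol | CC[C@@H](C)CO | intermediate
9 | (R)-2-methylbutanal | CC[C@@H](C)C=O | intermediate
10 | trimethyl[(4R)-2,4-dimethylhex-2-en-1-yl]silane (E/Z mixture) | CC[C@@H](C)C=C(C)C[Si](C)(C)C | intermediate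
11 | (2S,3R)-3-[(2R)-butan-2-yl]-2,4-dimethyl-1-[(1RS)-3-methyl-5-oxocyclohex-3-en-1-yl]-2-(trimethylsilyloxy)pent-4-en-1-one (pair of C8a epimers) | CC[C@@H](C)[C@H](C(C)=C)[C@](C)(O[Si](C)(C)C)C(=O)C1CC(=O)C=C(C)C1 | intermediate
12 | (2S,3R)-3-[(2R)-butan-2-yl]-2,4-dimethyl-1-[(1R)-3-methyl-5-oxocyclohex-3-en-1-yl]-2-(trimethylsilyloxy)pent-4-en-1-one (single C8a epimer) | CC[C@@H](C)[C@H](C(C)=C)[C@](C)(O[Si](C)(C)C)C(=O)[C@H]1CC(=O)C=C(C)C1 | intermediate
13 | (2S,3R,4E)-3-[(2R)-butan-2-yl]-2,4-dimethyl-1-[(1R)-3-methyl-5-oxocyclohex-3-en-1-yl]-5-nitro-2-(trimethylsilyloxy)pent-4-en-1-one | CC[C@@H](C)[C@H](/C(C)=C/[N+](=O)[O-])[C@](C)(O[Si](C)(C)C)C(=O)[C@H]1CC(=O)C=C(C)C1 | intermediate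
14 | (2S,3R,4E)-3-[(2R)-butan-2-yl]-1-[(1S)-5-(tert-butyldimethylsilyloxy)-3-methylcyclohexa-2,4-dien-1-yl]-2,4-dimethyl-5-nitro-2-(trimethylsilyloxy)pent-4-en-1-one (cycloaddition precursor) | CC[C@@H](C)[C@H](/C(C)=C/[N+](=O)[O-])[C@](C)(O[Si](C)(C)C)C(=O)[C@H]1CC(O[Si](C)(C)C(C)(C)C)=CC(C)=C1 | intermediate
15 | tricyclic nitro adduct: ring A fused to a bicyclo[2.2.2]oct-5-ene, C7 bridgehead OTBS, C5=C6, C4′ nitro syn to the alkene, C4 methyl endo, C2 OTMS, C1 ketone | CC[C@@H](C)[C@@H]1[C@]2(C)[C@@H]([N+](=O)[O-])[C@@]3(O[Si](C)(C)C(C)(C)C)C=C(C)[C@@H]2[C@H](C3)C(=O)[C@@]1(C)O[Si](C)(C)C | intermediate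
16 | dihydro adduct: as 15 with C5–C6 saturated, C5 methyl toward the C4–C4′ bridge | CC[C@@H](C)[C@@H]1[C@]2(C)[C@@H]([N+](=O)[O-])[C@@]3(O[Si](C)(C)C(C)(C)C)C[C@@H](C)[C@@H]2[C@H](C3)C(=O)[C@@]1(C)O[Si](C)(C)C | intermediate
17 | cage nitro diol: 16 without both silyl groups | CC[C@@H](C)[C@@H]1[C@]2(C)[C@@H]([N+](=O)[O-])[C@@]3(O)C[C@@H](C)[C@@H]2[C@H](C3)C(=O)[C@@]1(C)O | intermediate
18 | cis-decalin-1,7-dione: 2α-hydroxy, 2β,4α,5β-trimethyl, 3β-[(R)-butan-2-yl], 4β-(nitromethyl), H4a and H8a α | CC[C@@H](C)[C@@H]1[C@](C)(C[N+](=O)[O-])[C@@H]2[C@H](C)CC(=O)C[C@@H]2C(=O)[C@@]1(C)O | intermediate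
19 | nitrile oxide of 18 (C4′≡N–O) | CC[C@@H](C)[C@@H]1[C@](C)(C#[N+][O-])[C@@H]2[C@H](C)CC(=O)C[C@@H]2C(=O)[C@@]1(C)O | intermediate
20 | 4β-(4,5-dihydroisoxazol-3-yl) analogue of 18 | CC[C@@H](C)[C@@H]1[C@](C)(C3=NOCC3)[C@@H]2[C@H](C)CC(=O)C[C@@H]2C(=O)[C@@]1(C)O | intermediate
21 | 7-methylidene analogue of 20 (C1 ketone kept) | CC[C@@H](C)[C@@H]1[C@](C)(C3=NOCC3)[C@@H]2[C@H](C)CC(=C)C[C@@H]2C(=O)[C@@]1(C)O | intermediate
22 | 7α-hydroxy-7β-(hydroxymethyl) isoxazoline | CC[C@@H](C)[C@@H]1[C@](C)(C3=NOCC3)[C@@H]2[C@H](C)C[C@](O)(CO)C[C@@H]2C(=O)[C@@]1(C)O | intermediate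
23 | β-hydroxy imine (C4′=NH, CH2CH2OH) | CC[C@@H](C)[C@@H]1[C@](C)(C(=N)CCO)[C@@H]2[C@H](C)C[C@](O)(CO)C[C@@H]2C(=O)[C@@]1(C)O | intermediate
24 | (2S,3R,4R,4aR,5R,7R,8aS)-3-[(2R)-butan-2-yl]-2,7-dihydroxy-7-(hydroxymethyl)-4-(3-hydroxypropanoyl)-2,4,5-trimethyloctahydronaphthalen-1(2H)-one (CNP0112523.4) | CC[C@@H](C)[C@@H]1[C@](C)(C(=O)CCO)[C@@H]2[C@H](C)C[C@](O)(CO)C[C@@H]2C(=O)[C@@]1(C)O | target

Total step count: 16. Longest linear sequence: 14 steps (steps 1–3 and 6–16).

Steps most likely to fail

1. Step 10. Bond formation at the fully substituted carbon C4 may be too slow, so that hydrogen shifts in the silyloxydiene, migration of the C4a=C5 double bond toward C1, or oxygen closure of the nitronate overtake the cycloaddition. The fallback uses known chemistry, sets out from 14 and bypasses the cage. TBAF in THF at −78 °C liberates the ring B dienolate, whose γ-carbon C4a adds to C4 of the nitroalkene in an intramolecular vinylogous Michael addition. This closes ring A and gives, after protonation, the cis-fused enone nitromethyl ketol F1. Conjugate reduction of its enone from the α face with [(Ph3P)CuH]6 in toluene (or H2, Pd/C) returns to the route at 18. Control of C4 is weaker than in the cage, so isomers may have to be separated.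

2. Step 6. Facial discrimination at C2 and C3 in the chelate-controlled allylation may be poor, and the hindered allylsilane may add slowly. The fallback is a closed-transition-state allylboration and sets out from 9 and 6. Stork–Zhao olefination of 9 (Ph3P=C(I)CH3, THF, −78 °C) gives (R,Z)-2-iodo-4-methylhex-2-ene F2. Iodine–lithium exchange (tBuLi) and Matteson homologation with ClCH2B(OiPr)2 give the diisopropyl (Z)-allylboronate F3 with retention of geometry. Its allylboration of 6 under chiral biphenol catalysis ((S)-3,3'-dibromo-BINOL, toluene, −35 °C) goes through a chair transition state with the acyl group equatorial, in which the Z geometry translates into the required C2/C3 relationship, and gives the free tertiary homoallylic alcohol F4 as its pair of C8a epimers. TMSOTf and 2,6-lutidine then return to the route at 11.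

3. Step 8. Hydrogen loss from the nitro radical adduct may be unselective and give allylic nitro isomers, or the oxidant may attack ring B. The fallback is a polar three-step sequence and sets out from 12. mCPBA epoxidises the electron-rich 1,1-disubstituted alkene to the oxirane F5, leaving the enone alone. NaNO2 and MgSO4 in MeOH open it at the CH2 terminus to the tertiary β-nitro alcohol F6. Dehydration with (CF3CO)2O and Et3N at −40 °C (E1cB through the nitronate) returns to the route at 13.

Further compounds
F1 | step 10 | cis-fused enone: 4β-(nitromethyl)-2α-hydroxy decalin-1,7-dione with C5=C6 | CC[C@@H](C)[C@@H]1[C@](C)(C[N+](=O)[O-])[C@@H]2C(C)=CC(=O)C[C@@H]2C(=O)[C@@]1(C)O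
F2 | step 6 | (R,Z)-2-iodo-4-methylhex-2-ene | CC[C@@H](C)/C=C(\I)C
F3 | step 6 | diisopropyl [(2Z,4R)-2,4-dimethylhex-2-en-1-yl]boronate | CC[C@@H](C)/C=C(\CB(OC(C)C)OC(C)C)C
F4 | step 6 | (2S,3R)-3-[(2R)-butan-2-yl]-2-hydroxy-2,4-dimethyl-1-[(1RS)-3-methyl-5-oxocyclohex-3-en-1-yl]pent-4-en-1-one (pair of C8a epimers) | CC[C@@H](C)[C@H](C(C)=C)[C@](C)(O)C(=O)C1CC(=O)C=C(C)C1
F5 | step 8 | 2-methyloxiran-2-yl analogue of 12 (epoxide of the C4=CH2 alkene, both C4 epimers) | CC[C@@H](C)[C@H](C1(C)CO1)[C@](C)(O[Si](C)(C)C)C(=O)[C@H]2CC(=O)C=C(C)C2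
F6 | step 8 | tertiary β-nitro alcohol: C4(OH)(CH3)CH2NO2 analogue of 12 | CC[C@@H](C)[C@H](C(C)(O)C[N+](=O)[O-])[C@](C)(O[Si](C)(C)C)C(=O)[C@H]1CC(=O)C=C(C)C1
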